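Everything rests on cutting the C9–C10 bond of the oxepane ring (O, C5, C6, C7, C8, C9, C10). A samarium diiodide ketyl–olefin cyclisation joins a C9 aldehyde to the β-carbon of an (E)-β-alkoxycrotonate bound to the C5 oxygen; in one operation it closes this oxepane and sets both the C9 carbinol and the fully substituted ether carbon C10. The feature exploited is the O–C10(CH3)(C1)–C9(O) unit of that ring, a methyl-bearing ether carbon next to a carbinol. The precursor is a 2-methoxytetrahydrofuran (lactone carbon C12 masked as acetal) carrying trans at C8 the aldehyde and at C7 the C6–C5 arm with the crotonate and the C4 vinyl group.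

Key step: step 11

Remarks on the chemistry
- Atom labels follow germacrane numbering of the target: the ether oxygen bridges C5 and C10, the lactone is C12(=O)–O–C8 with C11 on C7, the ester sits on C9, C14 is the methyl on C10 and C15 the methyl on C4.
- The target SMILES is read as 4S, 5R, 7R, 8R, 9S, 10R with an (R)-2-methylbutanoate and a trans-fused lactone; the (R)-lactone acid 1 supplies 8R.
- Assumption on the precursor design: SmI2 cleaves an acyloxy group next to a ketyl quickly, so a lactone oxygen on C8 would be lost from the C9 ketyl. C12 is therefore carried as a methyl acetal from step 5 to step 17, which also leaves the C2 ethyl ester as the only carbonyl group in step 12. The acetal carbon is a mixture of both epimers, written without a descriptor in 9 to 26, and it disappears in step 17.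
- The free C5 hydroxyl of 15 could close onto C12 under acid, so 15 is kept away from acid.

Step 1
Reactants: 1 (R)-5-oxotetrahydrofuran-2-carboxylic acid
Product: 2 (R)-5-(hydroxymethyl)dihydrofuran-2(3H)-one
Conditions: BH3·SMe2, THF, 0 °C to rt; MeOH quench
Reagents that add atoms: none
Why: Borane reduces the free acid through its acyloxyborane much faster than the lactone (chemoselective borane reduction of a carboxylic acid), and the C8 stereocentre is not involved.

Step 2
Reactants: 2 (R)-5-(hydroxymethyl)dihydrofuran-2(3H)-one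
Product: 3 (R)-5-[(tert-butyldiphenylsilyloxy)methyl]dihydrofuran-2(3H)-one
Conditions: t-BuPh2SiCl, imidazole, DMF, rt
Reagents that add atoms: tert-butyl(chloro)diphenylsilane, CC(C)(C)[Si](Cl)(c1ccccc1)c1ccccc1
Why: Imidazole-promoted silylation of the only hydroxyl; this silyl ether should withstand enolate, cuprate, hydride, acidic methanol and alkaline peroxide until step 9.

Step 3
Reactants: 3 (R)-5-[(tert-butyldiphenylsilyloxy)methyl]dihydrofuran-2(3H)-one
Product: 5 (R)-5-[(tert-butyldiphenylsilyloxy)methyl]furan-2(5H)-one, via α-phenylselanyl lactone 4 (not isolated)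
Conditions: LiN(SiMe3)2, THF, −78 °C; PhSeBr; then H2O2, pyridine, CH2Cl2, 0 °C to rt
Reagents that add atoms: none
Why: Selenenylation of the lactone enolate and oxidation give a selenoxide that should undergo syn-elimination toward C7 (selenoxide elimination), leaving C8 untouched.

Step 4
Reactants: 5 (R)-5-[(tert-butyldiphenylsilyloxy)methyl]furan-2(5H)-one; 6 allylmagnesium bromide
Product: 8 (4R,5R)-4-allyl-5-[(tert-butyldiphenylsilyloxy)methyl]dihydrofuran-2(3H)-one, via silyl ketene acetal 7 (not isolated)
Conditions: CuBr·SMe2, Me3SiCl, THF, −78 °C; then aq. NH4Cl/HCl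
Reagents that add atoms: none
Why: Copper-mediated conjugate allylation, accelerated by Me3SiCl which traps the enolate as 7, should deliver the allyl group anti to the C8 silyloxymethyl group and so set C7 (7R, trans to C8); aqueous acid then hydrolyses 7.

Step 5
Reactants: 8 (4R,5R)-4-allyl-5-[(tert-butyldiphenylsilyloxy)methyl]dihydrofuran-2(3H)-one
Product: 10 (4R,5R)-4-allyl-5-[(tert-butyldiphenylsilyloxy)methyl]-2-methoxytetrahydrofuran, via lactol 9 (not isolated)
Conditions: i-Bu2AlH, CH2Cl2, −78 °C; then MeOH, PPTS, rt
Reagents that add atoms: methanol, CO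
Why: Half-reduction of the lactone at −78 °C and acid-catalysed acetalisation with methanol (Fischer-type glycosidation) turn the acyloxy oxygen on C8 into an acetal ether oxygen; the new C12 centre is removed later, so both epimers are carried.

Step 6
Reactants: 10 (4R,5R)-4-allyl-5-[(tert-butyldiphenylsilyloxy)methyl]-2-methoxytetrahydrofuran
Product: 12 2-[(2R,3R)-2-[(tert-butyldiphenylsilyloxy)methyl]-5-methoxytetrahydrofuran-3-yl]acetaldehyde, via ozonide 11 (not isolated)
Conditions: O3, CH2Cl2, −78 °C (Sudan red end point); then PPh3, −78 °C to rt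
Reagents that add atoms: ozone, [O-][O+]=O
Why: Ozonolysis of the terminal alkene with reductive work-up should give the C5 aldehyde, and the dye end point limits exposure of the acetal C–H bond to ozone.

Step 7
Reactants: 12 2-[(2R,3R)-2-[(tert-butyldiphenylsilyloxy)methyl]-5-methoxytetrahydrofuran-3-yl]acetaldehyde; 13 trans-but-2-ene
Product: 15 (2R,3S)-1-[(2R,3R)-2-[(tert-butyldiphenylsilyloxy)methyl]-5-methoxytetrahydrofuran-3-yl]-3-methylpent-4-en-2-ol, via borinate 14 (not isolated)
Conditions: 13, n-BuLi, KOtBu, THF, −78 to −45 °C; (−)-Ipc2BOMe, −78 °C; BF3·OEt2 (no excess); 12, −78 °C; then NaOH, H2O2, 0 °C to rt; Et3N-buffered silica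
Reagents that add atoms: none
Why: Brown crotylboration: the (E)-crotylborane reacts through a closed chair (Zimmerman–Traxler) transition state, so the E geometry gives the anti C4/C5 pair, and the isopinocampheyl groups of the (+)-α-pinene series should direct attack to the Si face of the aldehyde, setting 5R and 4S under reagent control; alkaline peroxide frees the alcohol from 14.

Step 8
Reactants: 15 (2R,3S)-1-[(2R,3R)-2-[(tert-butyldiphenylsilyloxy)methyl]-5-methoxytetrahydrofuran-3-yl]-3-methylpent-4-en-2-ol; 16 ethyl but-2-ynoate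
Product: 17 ethyl (E)-3-{[(2R,3S)-1-[(2R,3R)-2-[(tert-butyldiphenylsilyloxy)methyl]-5-methoxytetrahydrofuran-3-yl]-3-methylpent-4-en-2-yl]oxy}but-2-enoate
Conditions: PMe3 (0.5 equiv), CH2Cl2, 0 °C to rt
Reagents that add atoms: none
Why: Trialkylphosphine-catalysed oxa-Michael addition of an alcohol to an alk-2-ynoate (the phosphine adds first, the alkoxide adds to the vinylphosphonium ion and the phosphine leaves) should give the more stable (E)-β-alkoxycrotonate, and the neutral medium keeps the C5 hydroxyl from closing onto C12.

Step 9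
Reactants: 17 silyl-protected (E)-β-alkoxycrotonate
Product: 18 ethyl (E)-3-{[(2R,3S)-1-[(2R,3R)-2-(hydroxymethyl)-5-methoxytetrahydrofuran-3-yl]-3-methylpent-4-en-2-yl]oxy}but-2-enoate
Conditions: Bu4NF, THF, 0 °C to rt
Reagents that add atoms: none
Why: Fluoride-driven desilylation frees the C9 primary alcohol, while the vinylogous carbonate, the acetal and the vinyl group are inert to fluoride.

Step 10
Reactants: 18 C9 primary alcohol
Product: 19 ethyl (E)-3-{[(2R,3S)-1-[(2R,3R)-2-formyl-5-methoxytetrahydrofuran-3-yl]-3-methylpent-4-en-2-yl]oxy}but-2-enoate (key-step precursor)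
Conditions: Dess–Martin periodinane, NaHCO3, CH2Cl2, 0 °C to rt
Reagents that add atoms: none
Why: Dess–Martin oxidation stops at the aldehyde under buffered, non-enolising conditions, so the α-alkoxy centre C8 should not epimerise; the aldehyde is used at once.

Step 11
Reactants: 19 C9 aldehyde with the C5-O (E)-β-alkoxycrotonate and the C4 vinyl group
Product: 20 key-step product: 2-methoxytetrahydrofuran trans-fused at C7–C8 to the oxepane (O, C5–C10); 9S hydroxyl; 10R carbon with CH3 and CH2CO2Et; 5R carbon with the (S)-but-3-en-2-yl group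
Conditions: SmI2 (3 equiv), MeOH (3 equiv), THF, 0 °C
Reagents that add atoms: none
Why: SmI2 transfers one electron to the C9 aldehyde, the samarium ketyl, held against the crotonate carbonyl by chelation to trivalent samarium, adds to the β-carbon C10, and a second electron followed by protonation by methanol turns the α-ester radical into the ester. The closest known reaction type is the SmI2-induced reductive cyclisation of aldehydes onto β-alkoxyacrylates, which is established for β-methyl acceptors and for oxepane formation in trans-fused polyether work. The oxepane (O, C5, C6, C7, C8, C9, C10) closes in the 7-exo-trig mode. C10 is controlled by C5: in the chair-like chelate the C5 side chain lies pseudo-equatorial and the (E)-crotonate places the acetate arm cis to it across the ring oxygen with the methyl axial (10R); C9 is controlled by the chelate itself, which holds the ketyl oxygen anti to the arm and equatorial, trans also to the C8 oxygen (9S). The step needs 2,7-cis and 2,3-trans selectivity and ring closure ahead of ketyl reduction or loss of the C8 oxygen; the first is secured by the C5 centre together with the trans C7/C8 ring fusion, which puts both tethers equatorial, the second by C8 carrying an acetal ether oxygen and not an acyloxy group.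

Step 12
Reactants: 20 oxepane hydroxy ester
Product: 21 lactol between the C9 oxygen and C2 (C2 epimers; otherwise as 20)
Conditions: i-Bu2AlH (3 equiv), CH2Cl2, −78 °C; aq. potassium sodium tartrate
Reagents that add atoms: none
Why: i-Bu2AlH reduces the ethyl ester, the only carbonyl group in the molecule, to the aldehyde level, which should rest as the five-membered lactol with the C9 hydroxyl; any lactone formed between C9–O and C2 in step 11 would converge on the same lactol.

Step 13
Reactants: 21 lactol
Product: 22 diene: as 20 with a C10 allyl group (C1–C2=CH2) in place of CH2CO2Et and a free 9S hydroxyl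
Conditions: Ph3PCH3Br, KOtBu, THF, 0 °C to rt
Reagents that add atoms: methyltriphenylphosphonium bromide, C[P+](c1ccccc1)(c1ccccc1)c1ccccc1.[Br-]
Why: Wittig methylenation of the lactol through its open hydroxy aldehyde form should give the terminal alkene without touching any stereocentre.

Step 14
Reactants: 22 diene
Product: 23 bridged alkene: second oxepane (O, C10, C1, C2, C3, C4, C5) closed with a (Z)-C2=C3 bond; ten-membered carbocycle complete; 9S hydroxyl free
Conditions: second-generation Grubbs catalyst (H2IMes)(PCy3)Cl2Ru=CHPh (5 mol%), CH2Cl2 (2 mM), 40 °C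
Reagents that add atoms: none
Why: Ring-closing olefin metathesis of the two monosubstituted alkenes, which the key step has placed cis on C5 and C10, should close the seven-membered ring across the ether oxygen, driven by loss of ethene.

Step 15
Reactants: 23 bridged alkene
Product: 24 saturated 5,10-oxygen-bridged bicycle with the C12 methyl acetal and the free 9S hydroxyl
Conditions: H2 (1 atm), Pd/C, EtOAc, rt
Reagents that add atoms: none
Why: Heterogeneous hydrogenation of the only alkene, a cis-disubstituted one, creates no stereocentre and leaves acetal, ethers and alcohol untouched.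

Step 16
Reactants: 24 saturated bicyclic alcohol; 25 (R)-2-methylbutanoic acid
Product: 26 C9 (R)-2-methylbutanoate of 24
Conditions: 25, 2,4,6-trichlorobenzoyl chloride, Et3N, THF, rt; then 24, DMAP, toluene, rt to 40 °C
Reagents that add atoms: none
Why: Yamaguchi esterification acylates the hindered secondary C9 hydroxyl through the mixed anhydride without enolising the α-branched acid; it precedes step 17 because a free C9 hydroxyl would be oxidised there.

Step 17
Reactants: 26 acetal ester
Product: 27 11,13-dihydro target: trans γ-lactone C12(=O)–O–C8 with the C9 (R)-2-methylbutanoate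
Conditions: CrO3, H2SO4, H2O, acetone, 0 °C
Reagents that add atoms: water, O
Why: Jones oxidation: the aqueous acid hydrolyses the methyl acetal to the lactol and chromic acid oxidises it to the γ-lactone, while the ester and the ethers should be inert.

Step 18
Reactants: 27 lactone ester
Product: 30 target CNP0136059.1, via Mannich base 28 (not isolated), via methiodide 29 (not isolated)
Conditions: LiN(SiMe3)2 (1.05 equiv), THF, −78 °C; CH2=NMe2 I, −78 °C to rt; then MeI, MeOH, rt; then aq. NaHCO3, EtOAc, rt
Reagents that add atoms: N,N-dimethylmethyleneiminium iodide (Eschenmoser's salt), C=[N+](C)C.[I-]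
Why: The unhindered and more acidic C11 methylene of the lactone should be deprotonated in preference to the hindered tertiary α-C–H of the 2-methylbutanoate, and Mannich alkylation of this enolate, N-methylation and base-induced elimination of trimethylamine give the α-methylene lactone; any ester enolate would be aminomethylated and not reprotonated, so the acyl stereocentre should not be epimerised.

Compound list
1 | (R)-5-oxotetrahydrofuran-2-carboxylic acid | OC(=O)[C@H]1CCC(=O)O1 | starting material
2 | (R)-5-(hydroxymethyl)dihydrofuran-2(3H)-one | OC[C@H]1CCC(=O)O1 | intermediate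
3 | (R)-5-[(tert-butyldiphenylsilyloxy)methyl]dihydrofuran-2(3H)-one | CC(C)(C)[Si](OC[C@H]1CCC(=O)O1)(c1ccccc1)c1ccccc1 | intermediate
4 | (5R)-5-[(tert-butyldiphenylsilyloxy)methyl]-3-(phenylselanyl)dihydrofuran-2(3H)-one (C3 epimers; not isolated) | CC(C)(C)[Si](OC[C@H]1CC([Se]c2ccccc2)C(=O)O1)(c1ccccc1)c1ccccc1 | intermediate
5 | (R)-5-[(tert-butyldiphenylsilyloxy)methyl]furan-2(5H)-one | CC(C)(C)[Si](OC[C@H]1C=CC(=O)O1)(c1ccccc1)c1ccccc1 | intermediate
6 | allylmagnesium bromide | C=CC[Mg]Br | starting material
7 | (4R,5R)-4-allyl-5-[(tert-butyldiphenylsilyloxy)methyl]-2-(trimethylsilyloxy)-4,5-dihydrofuran (not isolated) | C[Si](C)(C)OC1=C[C@@H](CC=C)[C@H](CO[Si](C(C)(C)C)(c2ccccc2)c2ccccc2)O1 | intermediate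
8 | (4R,5R)-4-allyl-5-[(tert-butyldiphenylsilyloxy)methyl]dihydrofuran-2(3H)-one (C7/C8 trans) | O=C1C[C@@H](CC=C)[C@H](CO[Si](C(C)(C)C)(c2ccccc2)c2ccccc2)O1 | intermediate
9 | (4R,5R)-4-allyl-5-[(tert-butyldiphenylsilyloxy)methyl]tetrahydrofuran-2-ol (C2 epimers; not isolated) | OC1C[C@@H](CC=C)[C@H](CO[Si](C(C)(C)C)(c2ccccc2)c2ccccc2)O1 | intermediate
10 | (4R,5R)-4-allyl-5-[(tert-butyldiphenylsilyloxy)methyl]-2-methoxytetrahydrofuran (C2 = C12, both epimers) | COC1C[C@@H](CC=C)[C@H](CO[Si](C(C)(C)C)(c2ccccc2)c2ccccc2)O1 | intermediate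
11 | 1,2,4-trioxolane (ozonide) of the allyl group of 10 (not isolated) | COC1C[C@@H](CC2OCOO2)[C@H](CO[Si](C(C)(C)C)(c2ccccc2)c2ccccc2)O1 | intermediate
12 | 2-[(2R,3R)-2-[(tert-butyldiphenylsilyloxy)methyl]-5-methoxytetrahydrofuran-3-yl]acetaldehyde (C5 aldehyde) | COC1C[C@@H](CC=O)[C@H](CO[Si](C(C)(C)C)(c2ccccc2)c2ccccc2)O1 | intermediate
13 | trans-but-2-ene | C/C=C/C | starting material
14 | diisopinocampheylborinate of 15 at the C5 oxygen (not isolated) | COC1C[C@@H](C[C@@H](OB([C@@H]2C[C@@H]3C[C@H]([C@H]2C)C3(C)C)[C@@H]2C[C@@H]3C[C@H]([C@H]2C)C3(C)C)[C@@H](C)C=C)[C@H](CO[Si](C(C)(C)C)(c2ccccc2)c2ccccc2)O1 | intermediate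
15 | (2R,3S)-1-[(2R,3R)-2-[(tert-butyldiphenylsilyloxy)methyl]-5-methoxytetrahydrofuran-3-yl]-3-methylpent-4-en-2-ol (5R, 4S, anti) | COC1C[C@@H](C[C@@H](O)[C@@H](C)C=C)[C@H](CO[Si](C(C)(C)C)(c2ccccc2)c2ccccc2)O1 | intermediate
16 | ethyl but-2-ynoate | CC#CC(=O)OCC | starting material
17 | ethyl (E)-3-{[(2R,3S)-1-[(2R,3R)-2-[(tert-butyldiphenylsilyloxy)methyl]-5-methoxytetrahydrofuran-3-yl]-3-methylpent-4-en-2-yl]oxy}but-2-enoate | COC1C[C@@H](C[C@@H](O/C(C)=C/C(=O)OCC)[C@@H](C)C=C)[C@H](CO[Si](C(C)(C)C)(c2ccccc2)c2ccccc2)O1 | intermediate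
18 | ethyl (E)-3-{[(2R,3S)-1-[(2R,3R)-2-(hydroxymethyl)-5-methoxytetrahydrofuran-3-yl]-3-methylpent-4-en-2-yl]oxy}but-2-enoate | COC1C[C@@H](C[C@@H](O/C(C)=C/C(=O)OCC)[C@@H](C)C=C)[C@H](CO)O1 | intermediate
19 | ethyl (E)-3-{[(2R,3S)-1-[(2R,3R)-2-formyl-5-methoxytetrahydrofuran-3-yl]-3-methylpent-4-en-2-yl]oxy}but-2-enoate (key-step precursor; 4S,5R,7R,8R) | COC1C[C@@H](C[C@@H](O/C(C)=C/C(=O)OCC)[C@@H](C)C=C)[C@H](C=O)O1 | intermediate
20 | key-step product (4S,5R,7R,8R,9S,10R): 2-methoxytetrahydrofuran trans-fused at C7–C8 to the oxepane (O, C5–C10); C9 OH; C10 CH3 and CH2CO2Et; C5 (S)-but-3-en-2-yl | COC1C[C@H]2C[C@H]([C@@H](C)C=C)O[C@](C)(CC(=O)OCC)[C@@H](O)[C@@H]2O1 | intermediate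
21 | lactol of 20: C9–O–C2H(OH)–C1H2–C10 five-membered ring (C2 epimers) | COC1C[C@H]2C[C@H]([C@@H](C)C=C)O[C@]3(C)CC(O)O[C@H]3[C@@H]2O1 | intermediate
22 | diene: as 20 with C10 allyl in place of CH2CO2Et; C9 OH | COC1C[C@H]2C[C@H]([C@@H](C)C=C)O[C@](C)(CC=C)[C@@H](O)[C@@H]2O1 | intermediate
23 | bridged alkene: 5,10-oxygen-bridged ten-membered carbocycle with (Z)-C2=C3; C9 OH; C12 methyl acetal | COC1C[C@H]2C[C@H]3O[C@](C)(C/C=C\[C@@H]3C)[C@@H](O)[C@@H]2O1 | intermediate
24 | saturated bicyclic alcohol (4S,5R,7R,8R,9S,10R) with the C12 methyl acetal | COC1C[C@H]2C[C@H]3O[C@](C)(CCC[C@@H]3C)[C@@H](O)[C@@H]2O1 | intermediate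
25 | (R)-2-methylbutanoic acid | CC[C@@H](C)C(=O)O | starting material
26 | C9 (R)-2-methylbutanoate of 24 | COC1C[C@H]2C[C@H]3O[C@](C)(CCC[C@@H]3C)[C@@H](OC(=O)[C@H](C)CC)[C@@H]2O1 | intermediate
27 | 11,13-dihydro target (C11 = CH2) | O=C1C[C@H]2C[C@H]3O[C@](C)(CCC[C@@H]3C)[C@@H](OC(=O)[C@H](C)CC)[C@@H]2O1 | intermediate
28 | C11 dimethylaminomethyl lactone (Mannich base; C11 epimers; not isolated) | CN(C)CC1C(=O)O[C@@H]2[C@@H]1C[C@H]1O[C@](C)(CCC[C@@H]1C)[C@H]2OC(=O)[C@H](C)CC | intermediate
29 | trimethylammonium iodide of 28 (not isolated) | C[N+](C)(C)CC1C(=O)O[C@@H]2[C@@H]1C[C@H]1O[C@](C)(CCC[C@@H]1C)[C@H]2OC(=O)[C@H](C)CC.[I-] | intermediate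
30 | CNP0136059.1 | C=C1C(=O)O[C@@H]2[C@@H]1C[C@H]1O[C@](C)(CCC[C@@H]1C)[C@H]2OC(=O)[C@H](C)CC | target

Total step count: 18. Longest linear sequence: 18 steps (1 to 30); 6, 13, 16 and 25 are bought.

Steps most likely to fail

1. Step 11. The ketyl may be protonated and reduced to the C9 alcohol, or shed the C8 oxygen, before the slow seven-membered closure, or it may close through a non-chelated conformer with the wrong C9/C10 relationship. The fallback sets out from 19 and comes back at 20, and swaps the ketyl for a neutral α-silyloxy radical. PhSeSiMe3 (CH2Cl2, rt) would add across the aldehyde to give the O-trimethylsilyl hemiselenoacetal F1. Bu3SnH and AIBN (benzene, 80 °C, slow addition) would remove the phenylselanyl group, and the C9 radical would close 7-exo onto the crotonate (tin hydride radical cyclisation onto a β-alkoxyacrylate) to give the C9 trimethylsilyl ether F2. K2CO3 in MeOH would remove the silyl group and give 20.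

2. Step 14. Both arms on C5 and C10 must swing over the ring oxygen, which the trans-fused five-membered ring resists, so intermolecular metathesis to oligomers may win. The fallback sets out from 22 and comes back at 23, and replaces olefin metathesis by reductive carbonyl coupling. Ozonolysis of both terminal alkenes (O3, CH2Cl2, −78 °C; PPh3) would give the C2/C3 dialdehyde F3, whose C2 aldehyde should rest as the lactol with the C9 hydroxyl. An intramolecular McMurry coupling with low-valent titanium (TiCl3(DME)1.5, Zn–Cu, DME, reflux, slow addition) would then join C2 to C3 as the alkene 23.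

3. Step 8. Addition of the hindered secondary C5 hydroxyl to the β-substituted ynoate may be slow, so that phosphine-induced oligomerisation of the ynoate consumes the reagent and conversion stalls. The fallback sets out from 15 and comes back at 17, and uses stoichiometric alkoxide addition–elimination in place of phosphine catalysis. Deprotonation of 15 with NaH (THF, 0 °C) and reaction of the sodium alkoxide with ethyl (E)-3-chlorobut-2-enoate would give 17 directly; an acid-catalysed exchange is ruled out by the acetal. No new compound arises (F0).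

Further compounds
F1 | step 11 | O-trimethylsilyl hemiselenoacetal of aldehyde 19 (C9 epimers) | COC1C[C@@H](C[C@@H](O/C(C)=C/C(=O)OCC)[C@@H](C)C=C)[C@H](C(O[Si](C)(C)C)[Se]c2ccccc2)O1
F2 | step 11 | C9 trimethylsilyl ether of 20 | COC1C[C@H]2C[C@H]([C@@H](C)C=C)O[C@](C)(CC(=O)OCC)[C@@H](O[Si](C)(C)C)[C@@H]2O1
F3 | step 14 | C2/C3 dialdehyde from 22 (open form) | COC1C[C@H]2C[C@H]([C@@H](C)C=O)O[C@](C)(CC=O)[C@@H](O)[C@@H]2O1
F0 | step 8 | none | none
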